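The indole is cut at N1–C7a and C3–C3a. C5–Br and C6–Br of the benzo ring mirror each other across the C3a–C7a bond. The arene piece is therefore the symmetric 4,5-dibromobenzyne, and it does not matter which aryne carbon takes nitrogen. In one operation an N-tosyl α-amino ketone delivers N1, C2 and C3, closes the pyrrole ring and brings the aldehyde carbon along as a dimethyl acetal. The precursors are a dibrominated ortho-silylaryl triflate and TsNHCH2C(O)CH(OMe)2. The tosyl group then acidifies C2–H for magnesiation and bromination, and it is exchanged for methyl only at the robust aldehyde stage.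

Key step: step 5

Assumption: an N-sulfonyl-3-hydroxyindoline is not expected to lose water by itself under fluoride, so the crude carbinol is dehydrated with MsCl/Et3N inside step 5; acid is avoided there because it would ionise the acetal next to the carbinol.

Remark on the end game: bromine is placed at C2 through a C2 carbanion while tosyl is still on nitrogen. An electrophilic bromine source on an N-alkyl-3-(dimethoxymethyl)indole would attack C3 first, where the dimethoxymethyl group can leave as a stabilised cation. Such donor-substituted acetals also tolerate little handling. The target has no stereocentre.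

Step 1
Reactants: 1 3,4-dibromophenol
Product: 2 4,5-dibromo-2-iodophenol
Conditions: NIS (1.0 equiv), TsOH·H2O (10 mol %), MeCN, 0 °C → rt
Reagents that add atoms: N-iodosuccinimide, O=C1CCC(=O)N1I
Why: Electrophilic aromatic iodination, in which the hydroxyl group directs ortho because its para position carries bromine, and of the two ortho sites C6 is open and para to C3–Br whereas C2 is wedged between OH and Br.

Step 2
Reactants: 2 4,5-dibromo-2-iodophenol
Product: 6 4,5-dibromo-2-(trimethylsilyl)phenyl trifluoromethanesulfonate, via aryl trimethylsilyl ether 3 (not isolated), via aryllithium 4 (not isolated), via lithium phenoxide 5 (not isolated)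
Conditions: HMDS, THF, 70 °C, then evaporate; n-BuLi (1.05 equiv), THF, −100 → −78 °C; Tf2O, −78 °C → rt
Reagents that add atoms: hexamethyldisilazane, C[Si](C)(C)N[Si](C)(C)C; trifluoromethanesulfonic anhydride, O=S(=O)(OS(=O)(=O)C(F)(F)F)C(F)(F)F
Why: O-silylation, iodine–lithium exchange and retro-Brook rearrangement (anionic 1,3 O→C silyl shift) followed by O-triflation is the standard one-flask entry to ortho-silylaryl triflates, and it should tolerate the bromines because exchange at iodine is much faster than at bromine at −100 °C, aryllithium 4 has no ortho bromine to expel, and it is consumed at once by the intramolecular silyl shift to the unreactive phenoxide 5.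

Step 3
Reactants: 7 1,1-dimethoxypropan-2-one
Product: 8 3-bromo-1,1-dimethoxypropan-2-one
Conditions: Br2 (1.0 equiv), MeOH, 0 °C → rt
Reagents that add atoms: bromine, BrBr
Why: Acid-catalysed α-bromination of a ketone via its enol, which in methanol takes the unhindered methyl side rather than the acetal methine, while the solvent keeps the dimethyl acetal intact against the hydrogen bromide released.

Step 4
Reactants: 8 3-bromo-1,1-dimethoxypropan-2-one; 9 p-toluenesulfonamide
Product: 10 N-(3,3-dimethoxy-2-oxopropyl)-4-methylbenzenesulfonamide
Conditions: 9 (3 equiv), K2CO3 (1.5 equiv), acetone, rt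
Reagents that add atoms: none
Why: SN2 N-alkylation of the sulfonamide anion by a reactive α-bromo ketone, in which the threefold excess of 9 keeps the product from being alkylated a second time and K2CO3 is too weak to enolise the ketone extensively.

Step 5
Reactants: 6 4,5-dibromo-2-(trimethylsilyl)phenyl trifluoromethanesulfonate; 10 N-(3,3-dimethoxy-2-oxopropyl)-4-methylbenzenesulfonamide
Product: 14 5,6-dibromo-3-(dimethoxymethyl)-1-tosylindole, via 4,5-dibromobenzyne 11 (not isolated), via indolin-3-ol 12 (not isolated), via tertiary mesylate 13 (not isolated)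
Conditions: CsF (3 equiv), dry MeCN, rt, slow addition of 6 (1.3 equiv); filter, concentrate; MsCl, Et3N, CH2Cl2, 0 °C → rt
Reagents that add atoms: none
Why: Fluoride attacks silicon of 6 and triflate leaves (1,2-elimination) to give aryne 11; the caesium salt of 10 adds through nitrogen (N1–C7a), the ortho aryl anion so formed adds to the ketone (C3–C3a) to give carbinol 12, and 12 is mesylated via sulfene to 13, which loses methanesulfonate by base-induced removal of a C2 proton with aromatisation as the driving force. The closest known reaction type is the fluoride-induced aryne annulation of N-sulfonyl and N-aryl α-amino carbonyl compounds to indoles and indolin-3-ones. The pyrrole ring closes by a 5-exo-trig addition of the aryl anion to C=O. The only new stereocentre, C3 of 12, forms as a racemate and is erased on dehydration, so the product carries none. No regiochemistry arises because both aryne carbons are equivalent; attack through N rather than enolate carbon rests on N–H being the most acidic site of 10, and carbonyl capture ahead of protonation rests on the lack of any N–H in the adduct, the dry medium, the five-membered transition state and the inductive activation of the ketone by the two acetal oxygens. The aryl anion lies meta and para to the bromines, so no second aryne can form, and the basic dehydration spares the acetal.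

Step 6
Reactants: 14 5,6-dibromo-3-(dimethoxymethyl)-1-tosylindole
Product: 16 2,5,6-tribromo-3-(dimethoxymethyl)-1-tosylindole, via indol-2-ylmagnesium chloride 15 (not isolated)
Conditions: TMPMgCl·LiCl (1.2 equiv), THF, 0 °C; BrCl2C–CCl2Br, −20 °C → rt
Reagents that add atoms: 1,2-dibromo-1,1,2,2-tetrachloroethane, ClC(Cl)(Br)C(Cl)(Cl)Br
Why: Directed deprotonative magnesiation followed by electrophilic bromination, known for N-sulfonylindoles with magnesium amide bases: C2–H is the most acidic proton, flanked by the sulfonyl nitrogen and the coordinating acetal, and a magnesium amide neither exchanges with the C–Br bonds nor sets off a halogen dance.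

Step 7
Reactants: 16 2,5,6-tribromo-3-(dimethoxymethyl)-1-tosylindole
Product: 18 2,5,6-tribromo-1H-indole-3-carbaldehyde, via N–H acetal 17 (not isolated)
Conditions: KOH (5 equiv), THF/MeOH/H2O, 40 °C; then 2 M HCl to pH 1, rt
Reagents that add atoms: water, O
Why: Base hydrolysis of the N-sulfonyl group, eased by the good tribromoindolide leaving group and harmless to an acetal, is followed in the same flask by acid hydrolysis of the acetal, which once nitrogen is free is pushed out by the indole lone pair, so that the fragile N–H acetal 17 is never handled.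

Step 8
Reactants: 18 2,5,6-tribromo-1H-indole-3-carbaldehyde
Product: 19 2,5,6-tribromo-1-methylindole-3-carbaldehyde
Conditions: MeI (1.5 equiv), K2CO3, DMF, rt
Reagents that add atoms: iodomethane, CI
Why: SN2 N-methylation of the acidic N–H of a 3-formylindole (a vinylogous amide) under carbonate conditions, which contain no nucleophile able to displace the activated C2 bromine.

Compound list
1 | 3,4-dibromophenol | Oc1ccc(Br)c(Br)c1 | starting material
2 | 4,5-dibromo-2-iodophenol | Oc1cc(Br)c(Br)cc1I | intermediate
3 | (4,5-dibromo-2-iodophenoxy)trimethylsilane | C[Si](C)(C)Oc1cc(Br)c(Br)cc1I | intermediate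
4 | [4,5-dibromo-2-(trimethylsilyloxy)phenyl]lithium | [Li]c1cc(Br)c(Br)cc1O[Si](C)(C)C | intermediate
5 | lithium 4,5-dibromo-2-(trimethylsilyl)phenoxide | [Li+].[O-]c1cc(Br)c(Br)cc1[Si](C)(C)C | intermediate
6 | 4,5-dibromo-2-(trimethylsilyl)phenyl trifluoromethanesulfonate | C[Si](C)(C)c1cc(Br)c(Br)cc1OS(=O)(=O)C(F)(F)F | intermediate
7 | 1,1-dimethoxypropan-2-one | COC(OC)C(C)=O | starting material
8 | 3-bromo-1,1-dimethoxypropan-2-one | COC(OC)C(=O)CBr | intermediate
9 | p-toluenesulfonamide | Cc1ccc(cc1)S(N)(=O)=O | starting material
10 | N-(3,3-dimethoxy-2-oxopropyl)-4-methylbenzenesulfonamide | COC(OC)C(=O)CNS(=O)(=O)c1ccc(C)cc1 | intermediate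
11 | 4,5-dibromobenzyne (1,2-dibromo-4,5-didehydrobenzene) | BrC1=CC#CC=C1Br | intermediate
12 | 5,6-dibromo-3-(dimethoxymethyl)-1-tosylindolin-3-ol (racemic) | COC(OC)C1(O)CN(S(=O)(=O)c2ccc(C)cc2)c2cc(Br)c(Br)cc21 | intermediate
13 | 5,6-dibromo-3-(dimethoxymethyl)-1-tosylindolin-3-yl methanesulfonate (racemic) | COC(OC)C1(OS(C)(=O)=O)CN(S(=O)(=O)c2ccc(C)cc2)c2cc(Br)c(Br)cc21 | intermediate
14 | 5,6-dibromo-3-(dimethoxymethyl)-1-tosylindole | COC(OC)c1cn(S(=O)(=O)c2ccc(C)cc2)c2cc(Br)c(Br)cc12 | intermediate
15 | [5,6-dibromo-3-(dimethoxymethyl)-1-tosylindol-2-yl]magnesium chloride | COC(OC)c1c([Mg]Cl)n(S(=O)(=O)c2ccc(C)cc2)c2cc(Br)c(Br)cc12 | intermediate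
16 | 2,5,6-tribromo-3-(dimethoxymethyl)-1-tosylindole | COC(OC)c1c(Br)n(S(=O)(=O)c2ccc(C)cc2)c2cc(Br)c(Br)cc12 | intermediate
17 | 2,5,6-tribromo-3-(dimethoxymethyl)-1H-indole | COC(OC)c1c(Br)[nH]c2cc(Br)c(Br)cc12 | intermediate
18 | 2,5,6-tribromo-1H-indole-3-carbaldehyde | O=Cc1c(Br)[nH]c2cc(Br)c(Br)cc12 | intermediate
19 | 2,5,6-tribromo-1-methylindole-3-carbaldehyde | Cn1c(Br)c(C=O)c2cc(Br)c(Br)cc21 | target

Total step count: 8. Longest linear sequence: 6 steps (1, 2, 5, 6, 7, 8).

Steps most likely to fail

**Step 5.**
- The aryl anion may be protonated by unreacted sulfonamide or by acetonitrile before it closes the ring.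
- Arylation may occur through the enolate carbon, or the amino ketone may self-condense under fluoride.
- The fallback sets out from 6, 8 and 9 and returns at carbinol 12.
- Aryne 11 is released from 6 with CsF in MeCN in the presence of excess 9. Here plain N-arylation with protonation is the wanted outcome, and it should give N-(3,4-dibromophenyl)-4-methylbenzenesulfonamide F1.
- Iodination (NIS, CF3CO2H, MeCN) at the open ortho position, para to one bromine, should give N-(4,5-dibromo-2-iodophenyl)-4-methylbenzenesulfonamide F2.
- Deprotonation with MeMgCl and iodine–magnesium exchange with iPrMgCl·LiCl (THF, −30 °C) should give the N,C-bis(chloromagnesio) sulfonanilide F3.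
- The aryl carbon of F3 adds to the ketone of 8 at −40 °C to give N-[4,5-dibromo-2-(1-bromo-2-hydroxy-3,3-dimethoxypropan-2-yl)phenyl]-4-methylbenzenesulfonamide F4.
- Displacement of bromide by the sulfonamide nitrogen, on warming or with K2CO3 in DMF, closes the ring to 12, which is dehydrated as in step 5.
- The same two bonds are thus made in the opposite order by the known indole synthesis from ortho-metalated anilides and α-halo ketones. No aryl anion has to outrun a proton.

**Step 2.**
- Bromine–lithium exchange, or attack of butyllithium at silicon, may compete with exchange at iodine and be followed by halogen scrambling.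
- The fallback sets out from 2 and returns at 6.
- The free phenol is deprotonated with MeMgCl in the presence of LiCl, and the iodide is exchanged with iPrMgCl·LiCl (THF, −20 → 0 °C). This should give chloromagnesium 4,5-dibromo-2-(chloromagnesio)phenoxide F5.
- Excess TMSCl brings silicon in from outside and should give [4,5-dibromo-2-(trimethylsilyl)phenoxy]trimethylsilane F6.
- The O–Si bond of F6 is cleaved on mild aqueous work-up to give 4,5-dibromo-2-(trimethylsilyl)phenol F7.
- Separate triflation (Tf2O, pyridine, CH2Cl2, 0 °C) gives 6.
- No organolithium and no silyl migration are involved, and arylmagnesium species leave C–Br bonds alone at these temperatures.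

**Step 6.**
- Metalation may be incomplete, or misdirected to the tosyl methyl group or to C4–H and C7–H next to bromine. The hindered C2 anion may also be trapped sluggishly.
- The fallback sets out from 14 and returns at target 19.
- KOH in THF/MeOH/H2O removes the tosyl group to give 5,6-dibromo-3-(dimethoxymethyl)-1H-indole F8. Acidification in the same flask converts F8 into 5,6-dibromo-1H-indole-3-carbaldehyde F9.
- MeI and K2CO3 in DMF give 5,6-dibromo-1-methylindole-3-carbaldehyde F10.
- The aldehyde-tolerant zinc amide TMPZnCl·LiCl (THF, rt) zincates C2 next to the formyl group to give (5,6-dibromo-3-formyl-1-methylindol-2-yl)zinc chloride F11.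
- Bromine at −30 °C converts F11 into 19.
- The directing group is now the aldehyde instead of the sulfonyl group, and C2–Br is made last.

Further compounds
F1 | step 5 | N-(3,4-dibromophenyl)-4-methylbenzenesulfonamide | Cc1ccc(cc1)S(=O)(=O)Nc1ccc(Br)c(Br)c1
F2 | step 5 | N-(4,5-dibromo-2-iodophenyl)-4-methylbenzenesulfonamide | Cc1ccc(cc1)S(=O)(=O)Nc1cc(Br)c(Br)cc1I
F3 | step 5 | N,C-bis(chloromagnesio) sulfonanilide | Cc1ccc(cc1)S(=O)(=O)N([Mg]Cl)c1cc(Br)c(Br)cc1[Mg]Cl
F4 | step 5 | N-[4,5-dibromo-2-(1-bromo-2-hydroxy-3,3-dimethoxypropan-2-yl)phenyl]-4-methylbenzenesulfonamide (racemic) | COC(OC)C(O)(CBr)c1cc(Br)c(Br)cc1NS(=O)(=O)c1ccc(C)cc1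
F5 | step 2 | chloromagnesium 4,5-dibromo-2-(chloromagnesio)phenoxide | Cl[Mg]Oc1cc(Br)c(Br)cc1[Mg]Cl
F6 | step 2 | [4,5-dibromo-2-(trimethylsilyl)phenoxy]trimethylsilane | C[Si](C)(C)Oc1cc(Br)c(Br)cc1[Si](C)(C)C
F7 | step 2 | 4,5-dibromo-2-(trimethylsilyl)phenol | Oc1cc(Br)c(Br)cc1[Si](C)(C)C
F8 | step 6 | 5,6-dibromo-3-(dimethoxymethyl)-1H-indole | COC(OC)c1c[nH]c2cc(Br)c(Br)cc12
F9 | step 6 | 5,6-dibromo-1H-indole-3-carbaldehyde | O=Cc1c[nH]c2cc(Br)c(Br)cc12
F10 | step 6 | 5,6-dibromo-1-methylindole-3-carbaldehyde | Cn1cc(C=O)c2cc(Br)c(Br)cc21
F11 | step 6 | (5,6-dibromo-3-formyl-1-methylindol-2-yl)zinc chloride | Cn1c([Zn]Cl)c(C=O)c2cc(Br)c(Br)cc21
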